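**Strategy.** Everything rests on opening ring C of the flavanone at C3–C4 and O1–C2. Ring C is a β-aryloxy ketone in which O1 is the ring A phenol oxygen ortho to the aroyl carbon C4, and the key step uses that oxygen twice. It chelates monovalent rhodium so that the formyl C–H of a protected phloroglucinaldehyde adds across a terminal aryl alkyne (C3–C4), and it then closes O1–C2 by a catalyst-controlled oxa-Michael addition that sets C2. The precursor is the complete all-trans cyclohexene, built by an asymmetric Diels–Alder reaction between a 2'-hydroxychalcone and a dehydroprenyl arene diene whose ring B already carries the ethynyl group.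

Key step: step 11

Assumption: the sense of induction of the chiral borate is taken as written, (R)-VANOL for the (1S,5R,6S) cyclohexene. It has an available antipode that would replace it unchanged in procedure if a pilot run shows the opposite sense. The cinchona thiourea is available as either pseudo-enantiomer, and the one that leads to (2S)-C2 is assigned by a pilot run.

Step 1
Reactants: 1 2-iodoresorcinol (2-iodobenzene-1,3-diol)
Product: 2 2,4-dihydroxy-3-iodobenzaldehyde
Conditions: POCl3, DMF, MeCN, 0 to 25 °C; then H2O, 50 °C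
Reagents that add atoms: N,N-dimethylformamide CN(C)C=O; water O
Why: Vilsmeier–Haack formylation of a resorcinol should go at the only activated position (ortho to one hydroxyl, para to the other), which fixes the 1,2,3,4-substitution pattern of ring B without a regiochemical choice.

Step 2
Reactants: 2 2,4-dihydroxy-3-iodobenzaldehyde
Product: 3 3-iodo-2,4-bis(methoxymethoxy)benzaldehyde
Conditions: NaH, MOMCl, DMF, 0 to 25 °C
Reagents that add atoms: chloromethyl methyl ether COCCl
Why: Williamson-type O-alkylation of both sodium phenoxides should protect even the hydrogen-bonded 2-hydroxyl, giving acetal ethers that survive all later basic and organometallic steps.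

Step 3
Reactants: 4 2-methylbut-1-en-3-yne
Product: 5 (E)-4,4,5,5-tetramethyl-2-(3-methylbuta-1,3-dien-1-yl)-1,3,2-dioxaborolane
Conditions: pinacolborane, Cp2Zr(H)Cl (5 mol %), Et3N (10 mol %), neat, 60 °C
Reagents that add atoms: pinacolborane B1OC(C)(C)C(C)(C)O1
Why: Zirconium-catalysed syn hydroboration of the terminal alkyne should be chemoselective over the 1,1-disubstituted alkene and give the (E)-dienylboronate.

Step 4
Reactants: 3 3-iodo-2,4-bis(methoxymethoxy)benzaldehyde; 5 (E)-dienylboronate
Product: 6 2,4-bis(methoxymethoxy)-3-[(1E)-3-methylbuta-1,3-dien-1-yl]benzaldehyde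
Conditions: Pd(OAc)2 (5 mol %), SPhos (10 mol %), K3PO4, dioxane/H2O, 80 °C
Reagents that add atoms: none
Why: Suzuki–Miyaura coupling with a bulky biarylphosphine should let zerovalent palladium insert into the doubly ortho-flanked C–I bond and transfer the dienyl group with retention of the (E) geometry.

Step 5
Reactants: 6 dienyl benzaldehyde
Product: 7 1-ethynyl-2,4-bis(methoxymethoxy)-3-[(1E)-3-methylbuta-1,3-dien-1-yl]benzene
Conditions: dimethyl (1-diazo-2-oxopropyl)phosphonate, K2CO3, MeOH, 0 to 25 °C
Reagents that add atoms: dimethyl (1-diazo-2-oxopropyl)phosphonate CC(=O)C(=[N+]=[N-])P(=O)(OC)OC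
Why: Ohira–Bestmann homologation should convert the non-enolisable aldehyde into the terminal alkyne under mild carbonate conditions that leave the diene and the acetal ethers untouched.

Step 6
Reactants: 8 2',4'-dihydroxyacetophenone
Product: 9 2'-hydroxy-4'-(methoxymethoxy)acetophenone
Conditions: MOMCl (1.1 equiv), K2CO3, acetone, 25 °C
Reagents that add atoms: chloromethyl methyl ether COCCl
Why: With a weak base only the non-chelated 4'-phenol should be alkylated, which keeps the 2'-hydroxyl free for boron chelation in step 9.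

Step 7
Reactants: 10 2,4-dihydroxybenzaldehyde
Product: 11 2,4-bis(methoxymethoxy)benzaldehyde
Conditions: NaH, MOMCl, DMF, 0 to 25 °C
Reagents that add atoms: chloromethyl methyl ether COCCl
Why: Exhaustive O-alkylation of the bis-phenoxide should mask both phenols so that the aldehyde stays electrophilic in the aldol condensation.

Step 8
Reactants: 9 2'-hydroxy-4'-(methoxymethoxy)acetophenone; 11 2,4-bis(methoxymethoxy)benzaldehyde
Product: 12 (E)-3-[2,4-bis(methoxymethoxy)phenyl]-1-[2-hydroxy-4-(methoxymethoxy)phenyl]prop-2-en-1-one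
Conditions: KOH, EtOH/H2O, 25 °C
Reagents that add atoms: none
Why: Claisen–Schmidt condensation of the methyl ketone enolate with the non-enolisable aldehyde, followed by E1cB dehydration, should give the thermodynamic (E)-chalcone.

Step 9
Reactants: 12 2'-hydroxychalcone; 7 ethynyl aryl diene
Product: 13 [(1S,2S,6R)-6-[2,4-bis(methoxymethoxy)phenyl]-2-[3-ethynyl-2,6-bis(methoxymethoxy)phenyl]-4-methylcyclohex-3-en-1-yl][2-hydroxy-4-(methoxymethoxy)phenyl]methanone (all-trans adduct)
Conditions: (R)-VANOL, BH3·THF, AcOH, THF, 25 °C, then evaporation of volatiles; 12 then 7, PhCF3, 25 °C; aqueous work-up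
Reagents that add atoms: none
Why: Asymmetric Diels–Alder reaction in which the 2'-hydroxyl and carbonyl of 12 bind the chiral borate, which should activate the enone and shield one of its faces. The aryl-bearing diene terminus bonds to the α-carbon, the (E)-enone gives the trans aryl/aroyl pair, the exo approach gives the trans relation to the ring B aryl group, and the ligand sets the absolute configuration of all three centres; the endo isomer is removed by chromatography.

Step 10
Reactants: 14 2,4,6-trihydroxybenzaldehyde
Product: 15 2-hydroxy-4,6-bis(methoxymethoxy)benzaldehyde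
Conditions: MOMCl (2.1 equiv), K2CO3, acetone, 0 to 25 °C
Reagents that add atoms: chloromethyl methyl ether COCCl
Why: Two equivalents of the alkylating agent with a weak base should leave one hydrogen-bonded ortho-hydroxyl free, which is the oxygen that later becomes O1.

Step 11
Reactants: 13 all-trans ethynyl adduct; 15 2-hydroxy-4,6-bis(methoxymethoxy)benzaldehyde
Product: 17 (2S)-2-{3-[(1S,5R,6S)-5-[2,4-bis(methoxymethoxy)phenyl]-6-[2-hydroxy-4-(methoxymethoxy)benzoyl]-3-methylcyclohex-2-en-1-yl]-2,4-bis(methoxymethoxy)phenyl}-5,7-bis(methoxymethoxy)-2,3-dihydro-4H-chromen-4-one, via 2'-hydroxychalcone 16 (not isolated)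
Conditions: [RhCl(cod)]2 (2.5 mol %), dppf [Fe(C5H4PPh2)2] (5 mol %), Na2CO3 (5 mol %), toluene, 70 °C; then 1-[3,5-bis(trifluoromethyl)phenyl]-3-(6'-methoxycinchonan-9-yl)thiourea (20 mol %; 9-epi-quinine or 9-epi-quinidine form, whichever leads to the (2S)-flavanone), toluene, 0 °C
Reagents that add atoms: none
Why: The free ortho-hydroxyl of 15 binds rhodium as a phenoxide and steers oxidative addition into the formyl C–H bond; syn hydrometalation of the terminal alkyne of 13 with rhodium at the unhindered terminus and C–C reductive elimination should give the linear (E)-2'-hydroxychalcone 16 (new C3–C4 bond), which is the known salicylaldehyde–alkyne hydroacylation. The same phenol then adds to the enone β-carbon in a 6-endo-trig oxa-Michael closure (new O1–C2 bond), as in the tandem hydroacylation/oxa-Michael route to chroman-4-ones, here run with a bifunctional cinchona thiourea whose quinuclidine deprotonates the phenol while the thiourea holds the enone carbonyl. C2 is the only new stereocentre, and its (S) configuration must come from the catalyst, because the cyclohexene stereotriad on ring B is too remote to direct the closure. The step needs linear regioselectivity, which the terminal alkyne and its ortho-acetal flank should secure, and chemoselectivity for the alkyne over the trisubstituted ring alkene and the diaryl ketone, neither of which should insert into the Rh–H bond. It also needs kinetic control in the closure (low temperature, weak base), so that the retro-oxa-Michael pathway that would equilibrate C2 stays slow. The 6'-acetal ether twists the aroyl unit and should favour the closed flavanone over the chalcone.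

Step 12
Reactants: 17 heptakis(methoxymethyl) ether of kuwanon L
Product: 18 kuwanon L, (2S)-2-{3-[(1S,5R,6S)-6-(2,4-dihydroxybenzoyl)-5-(2,4-dihydroxyphenyl)-3-methylcyclohex-2-en-1-yl]-2,4-dihydroxyphenyl}-5,7-dihydroxy-2,3-dihydro-4H-chromen-4-one
Conditions: HCl (1.25 M in MeOH), MeOH/THF, 35 °C
Reagents that add atoms: none
Why: Acid-catalysed acetal exchange with methanol should remove all seven methoxymethyl groups under conditions that avoid the base-mediated ring opening of ring C, so that C2 and the ketone α-centre keep their configuration.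

**Compound list**
1 | 2-iodoresorcinol | Oc1cccc(O)c1I | starting material
2 | 2,4-dihydroxy-3-iodobenzaldehyde | O=Cc1ccc(O)c(I)c1O | intermediate
3 | 3-iodo-2,4-bis(methoxymethoxy)benzaldehyde | O=Cc1ccc(OCOC)c(I)c1OCOC | intermediate
4 | 2-methylbut-1-en-3-yne | C=C(C)C#C | starting material
5 | (E)-4,4,5,5-tetramethyl-2-(3-methylbuta-1,3-dien-1-yl)-1,3,2-dioxaborolane | C=C(C)/C=C/B1OC(C)(C)C(C)(C)O1 | intermediate
6 | 2,4-bis(methoxymethoxy)-3-[(1E)-3-methylbuta-1,3-dien-1-yl]benzaldehyde | O=Cc1ccc(OCOC)c(/C=C/C(C)=C)c1OCOC | intermediate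
7 | 1-ethynyl-2,4-bis(methoxymethoxy)-3-[(1E)-3-methylbuta-1,3-dien-1-yl]benzene | C#Cc1ccc(OCOC)c(/C=C/C(C)=C)c1OCOC | intermediate
8 | 2',4'-dihydroxyacetophenone | CC(=O)c1ccc(O)cc1O | starting material
9 | 2'-hydroxy-4'-(methoxymethoxy)acetophenone | CC(=O)c1ccc(OCOC)cc1O | intermediate
10 | 2,4-dihydroxybenzaldehyde | O=Cc1ccc(O)cc1O | starting material
11 | 2,4-bis(methoxymethoxy)benzaldehyde | O=Cc1ccc(OCOC)cc1OCOC | intermediate
12 | (E)-3-[2,4-bis(methoxymethoxy)phenyl]-1-[2-hydroxy-4-(methoxymethoxy)phenyl]prop-2-en-1-one | COCOc1ccc(C(=O)/C=C/c2ccc(OCOC)cc2OCOC)c(O)c1 | intermediate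
13 | all-trans (1S,2S,6R) Diels–Alder adduct carrying the ring B ethynyl group | CC1=C[C@H](c2c(OCOC)ccc(C#C)c2OCOC)[C@@H](C(=O)c2ccc(OCOC)cc2O)[C@H](c2ccc(OCOC)cc2OCOC)C1 | intermediate
14 | 2,4,6-trihydroxybenzaldehyde | O=Cc1c(O)cc(O)cc1O | starting material
15 | 2-hydroxy-4,6-bis(methoxymethoxy)benzaldehyde | O=Cc1c(O)cc(OCOC)cc1OCOC | intermediate
16 | (E)-2'-hydroxychalcone from hydroacylation of 13 with 15 | CC1=C[C@H](c2c(OCOC)ccc(/C=C/C(=O)c3c(O)cc(OCOC)cc3OCOC)c2OCOC)[C@@H](C(=O)c2ccc(OCOC)cc2O)[C@H](c2ccc(OCOC)cc2OCOC)C1 | intermediate (not isolated)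
17 | heptakis(methoxymethyl) ether of kuwanon L, (2S) | CC1=C[C@H](c2c(OCOC)ccc([C@@H]3CC(=O)c4c(OCOC)cc(OCOC)cc4O3)c2OCOC)[C@@H](C(=O)c2ccc(OCOC)cc2O)[C@H](c2ccc(OCOC)cc2OCOC)C1 | intermediate
18 | kuwanon L | CC1=C[C@H](c2c(O)ccc([C@@H]3CC(=O)c4c(O)cc(O)cc4O3)c2O)[C@@H](C(=O)c2ccc(O)cc2O)[C@H](c2ccc(O)cc2O)C1 | target

**Step count.** Total: 12 steps. Longest linear sequence: 7 steps (steps 1, 2, 4, 5, 9, 11, 12).

**Steps most likely to fail**

Step 11. The hydroacylation may stall or lose linear regioselectivity with these hindered, electron-rich partners. The ring closure may also show poor facial selectivity, either because base-mediated background cyclisation starts before the chiral catalyst is added or because reversible ring opening equilibrates C2. The fallback sets out from 13 and 15 and comes back to the route at 17. Only the rhodium stage is run and chalcone 16 is isolated. Copper-catalysed asymmetric conjugate borylation (CuCl, NaOt-Bu, bis(pinacolato)diboron, MeOH, THF, with the Josiphos ligand (S)-1-[(R)-2-(diphenylphosphino)ferrocenyl]ethyldicyclohexylphosphine, Fe(C5H5)(C5H3(PPh2)CH(CH3)PCy2)) then gives the (R)-β-boryl ketone F1. Oxidation with NaBO3·4H2O in THF/H2O gives, with retention, the (R)-β-hydroxy ketone F2. Mitsunobu cyclodehydration (PPh3, DIAD, THF, 0 °C) lets the ring A phenol displace the activated benzylic hydroxyl with inversion, which gives the (2S)-flavanone 17. In this way C2 is set by a reagent-controlled C–B bond formation and a stereospecific substitution, not by the reversible oxa-Michael step.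

Step 9. The acetal-protected, electron-rich chalcone may react slowly under boron activation, the exo/endo preference may be low, and the facial selectivity may be insufficient or of the wrong sense. The fallback sets out from 7 and 12 and comes back at 13. A thermal Diels–Alder reaction activated only by the internal hydrogen bond (toluene, sealed tube, 160 °C) should give the racemic all-trans adduct after chromatographic removal of the endo isomer. Preparative chromatography on a chiral stationary phase then separates 13 from its enantiomer, the (1R,2R,6S) adduct F3. Absolute configuration is thus secured by resolution, not by reagent control.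

Step 12. Acid may open ring C at the benzylic O1–C2 bond once the ring B phenols are free and so erode C2, a ring B phenol may add to the ring alkene, or the hindered acetals may cleave incompletely. The fallback sets out from 13 and comes back at 18; it changes the protecting groups before C2 exists. Acid methanolysis of 13 (HCl, MeOH, 25 °C) gives the hexaphenol alkyne F4. Silylation (TBSCl, imidazole, DMF) gives the pentakis(tert-butyldimethylsilyl) ether F5, with the chelated hydroxyl left free. The aldehyde partner is made from 14 in the same way (TBSCl 2 equiv, imidazole, CH2Cl2) as 2-hydroxy-4,6-bis(tert-butyldimethylsilyloxy)benzaldehyde F6. The conditions of step 11 then join F5 and F6 through the silylated chalcone F7 to the heptakis(silyl) flavanone F8. Buffered HF·pyridine in THF at 0 °C removes the silyl groups at near-neutral pH and gives 18.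

**Further compounds**
F1 | step 11 | (R)-β-(pinacolboryl) ketone from conjugate borylation of 16 | CC1=C[C@H](c2c(OCOC)ccc([C@H](B3OC(C)(C)C(C)(C)O3)CC(=O)c3c(O)cc(OCOC)cc3OCOC)c2OCOC)[C@@H](C(=O)c2ccc(OCOC)cc2O)[C@H](c2ccc(OCOC)cc2OCOC)C1
F2 | step 11 | (R)-β-hydroxy ketone from oxidation of F1 | CC1=C[C@H](c2c(OCOC)ccc([C@H](O)CC(=O)c3c(O)cc(OCOC)cc3OCOC)c2OCOC)[C@@H](C(=O)c2ccc(OCOC)cc2O)[C@H](c2ccc(OCOC)cc2OCOC)C1
F3 | step 9 | (1R,2R,6S) enantiomer of adduct 13 | CC1=C[C@@H](c2c(OCOC)ccc(C#C)c2OCOC)[C@H](C(=O)c2ccc(OCOC)cc2O)[C@@H](c2ccc(OCOC)cc2OCOC)C1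
F4 | step 12 | hexaphenol alkyne from 13 | CC1=C[C@H](c2c(O)ccc(C#C)c2O)[C@@H](C(=O)c2ccc(O)cc2O)[C@H](c2ccc(O)cc2O)C1
F5 | step 12 | pentakis(tert-butyldimethylsilyl) ether of F4 | CC1=C[C@H](c2c(O[Si](C)(C)C(C)(C)C)ccc(C#C)c2O[Si](C)(C)C(C)(C)C)[C@@H](C(=O)c2ccc(O[Si](C)(C)C(C)(C)C)cc2O)[C@H](c2ccc(O[Si](C)(C)C(C)(C)C)cc2O[Si](C)(C)C(C)(C)C)C1
F6 | step 12 | 2-hydroxy-4,6-bis(tert-butyldimethylsilyloxy)benzaldehyde | O=Cc1c(O)cc(O[Si](C)(C)C(C)(C)C)cc1O[Si](C)(C)C(C)(C)C
F7 | step 12 | silylated (E)-2'-hydroxychalcone from F5 and F6 | CC1=C[C@H](c2c(O[Si](C)(C)C(C)(C)C)ccc(/C=C/C(=O)c3c(O)cc(O[Si](C)(C)C(C)(C)C)cc3O[Si](C)(C)C(C)(C)C)c2O[Si](C)(C)C(C)(C)C)[C@@H](C(=O)c2ccc(O[Si](C)(C)C(C)(C)C)cc2O)[C@H](c2ccc(O[Si](C)(C)C(C)(C)C)cc2O[Si](C)(C)C(C)(C)C)C1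
F8 | step 12 | heptakis(tert-butyldimethylsilyl) ether of kuwanon L | CC1=C[C@H](c2c(O[Si](C)(C)C(C)(C)C)ccc([C@@H]3CC(=O)c4c(O[Si](C)(C)C(C)(C)C)cc(O[Si](C)(C)C(C)(C)C)cc4O3)c2O[Si](C)(C)C(C)(C)C)[C@@H](C(=O)c2ccc(O[Si](C)(C)C(C)(C)C)cc2O)[C@H](c2ccc(O[Si](C)(C)C(C)(C)C)cc2O[Si](C)(C)C(C)(C)C)C1
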